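The columns of a run cannot be the whole flask: at 10.0 h the eta run leaves 10.4% of the substrate charged unshown.

| flask | substrate | partner | remark | time |
|---|---|---|---|---|
| eta | 0.99 M | 1.8 M | run made earlier |  |
| theta | 0.99 M | 2.8 M | run made earlier |  |
| zeta | 1.5 M | 1.29 M | run made earlier |  |
| flask | 0.99 M | 1.29 M |  | 15 h |

| run | time / h | substrate / % | target / % | open intermediate / % |
|---|---|---|---|---|
| eta | 0.667 | 53.4 | 14.7 | 27.3 |
| eta | 2.00 | 15.3 | 29.9 | 45.2 |
| eta | 3.00 | 9.1 | 31.0 | 49.7 |
| eta | 5.00 | 2.9 | 33.6 | 54.0 |
| eta | 6.00 | 0.3 | 29.4 | 52.1 |
| eta | 10.0 | 3.0 | 33.7 | 52.9 |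
| theta | 0.667 | 53.6 | 20.1 | 22.9 |
| theta | 1.33 | 29.2 | 29.9 | 32.3 |
| theta | 2.00 | 17.3 | 36.6 | 36.6 |
| theta | 3.00 | 8.0 | 37.7 | 40.6 |
| theta | 5.00 | 3.9 | 41.5 | 40.7 |
| theta | 10.0 | 4.0 | 41.0 | 40.1 |
| zeta | 2.00 | 16.0 | 22.4 | 56.0 |
| zeta | 4.00 | 5.1 | 23.4 | 65.1 |
| zeta | 5.00 | 4.2 | 22.0 | 65.8 |
| zeta | 8.00 | 3.9 | 23.4 | 64.9 |
| zeta | 10.0 | 2.9 | 22.5 | 64.7 |

(scatter of a reading: 1 percentage point)

1. why nothing more happens at 15 h, or that something still does (forward and back rates have come level / it is still moving / all of the substrate has reacted / the partner has run out first)
2. conversion of substrate at 15 h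
3. amount of target at 15 h, in percent of the substrate charged
4. amount of open intermediate at 15 h, in percent of the substrate charged

- steps under discussion: open intermediate + second intermediate <-> target; target <-> isomer of the product; partner -> second intermediate; substrate <-> open intermediate
- the reaction counts as stopped when no species that holds the substrate changes by six tenths of a point or more over the second half of the time

1. I take that remainder as isomer of the product. Target plus isomer I call bound. Each unit of bound has used one unit of second intermediate.

2. I treat partner → second intermediate as fast, so c(second intermediate) = partner charged − c(bound). Then I form the binding ratio, c(bound) / (c(open intermediate) · c(second intermediate)), an apparent equilibrium constant. The late eta readings give 0.611 /M.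

3. But that is one run, and the fast step is my assumption. The other runs differ in their charges. So I check: theta gives 0.621 /M and zeta 0.623 /M, level with eta. Their mean is the binding ratio I carry, 0.618 /M.

4. Will this flask be flat by 15 h? Zeta has the same partner charge, and its target moves 0.9 percentage points between 4.00 h and 10.0 h, less than the scatter. So I expect rest.

5. Not all unbound substrate is open, though. Pooled late readings put 94.1% of it open and 73.4% of bound as target.

6. Solving the ratio for this flask gives c(bound) = 0.350 M. My reckoning: target 26.0%, open intermediate 60.8%, conversion 96.2%.

The forecast says forward and back rates have come level, with conversion 96.3%, target 26.2% and open intermediate 61.5%: “The late readings in all three runs are flat”.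

In the flask, the partner has run out first, with conversion 97.7%, target 25.8% and open intermediate 61.6%. At 15.0 h partner stands at 0% of its charge and second intermediate at 0.932 M.

    open intermediate + second intermediate ⇌ target (K = 0.450 /M, k = 7.90 × 10⁻⁴ /M/s)
    target ⇌ isomer of the product (K = 0.400, k = 1.30 × 10⁻⁴ /s)
    partner → second intermediate (k = 0.00810 /s)
    substrate ⇌ open intermediate (K = 27.0, k = 2.60 × 10⁻⁴ /s)

With 0.618 /M, this flask's 61.6% of open intermediate and 0.932 M of second intermediate call for 35.5% bound, and it holds 36.1%. For the neighbour flask with 0.77 M of partner, the same reckoning gives c(bound) = 0.235 M, so target 17.4% and open intermediate 71.8%; that neighbour gives target 17.4% and open intermediate 73.0%. The asked flask has come to rest: over its second half no share moved more than 0.076 points, and its conversion stays put with longer time. At 150 h its open intermediate differs from the value at 15 h by 3.0 × 10⁻⁵ points.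

The numbers in the tables were generated by integration with constants of no real substance; scatter was added.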